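**Retrosynthetic overview**
1. Target 16 ⇐ triol 15 (oxidise C3/C22) ⇐ epoxide 14 (trans-diaxial hydride opening sets C14 and C15) ⇐ 13 (Wittig at C10) ⇐ 12 (face-selective epoxidation of the C14=C15 olefin).
2. 12 ⇐ acyclic tetraepoxide 9 by a one-flask double epoxonium cascade: in each half the oxepane (rings A and D) closes first, then the cyclohexane (rings B and C). The left terminator is an enol silane, the right one the C14=C15 alkene.
3. 9 ⇐ 2 + 8: the central C12–C13 bond is made by a new nickel-catalysed reductive conjugate allylation that also delivers the regiodefined enol silane.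
4. 2 ⇐ farnesyl acetate 1 and 8 ⇐ geranylacetone 3 by Shi epoxidation (organocatalytic; every stereocentre of the target descends from these epoxides) and α-methylenation.

Assumption: squalene numbering is used (chain C1–C24; methyl carbons C25–C30 on C2, C6, C10, C15, C19, C23; α = face anti to the angular methyls C26/C29; ring A = left oxepane, ring B = left cyclohexane, ring C = right cyclohexane, ring D = right oxepane), and the Shi ketone is used as its L-fructose-derived enantiomer (ent-Shi ketone), which the required (S)-epoxides demand.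

**Route**

Step 1
Reactants: 1 (2E,6E)-farnesyl acetate
Product: 2 (2E,6S,7S,10S)-6,7:10,11-diepoxy-3,7,11-trimethyldodec-2-en-1-yl acetate
Conditions: ent-Shi ketone (30 mol%), KHSO5 (as 2KHSO5·KHSO4·K2SO4), K2CO3, Bu4NHSO4, MeCN/CH2(OMe)2–aq. Na2B4O7 buffer (pH 10.5), 0 °C
Reagents that add atoms: potassium peroxymonosulfate KHSO5, [K+].[O-]S(=O)(=O)OO
Why: Shi asymmetric epoxidation (chiral dioxirane, spiro transition state) oxidises only the two electron-rich trisubstituted alkenes because the allylic acetate deactivates C14=C15, and the L-series ketone sets C18, C19 and C22 as S.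

Step 2
Reactants: 3 (E)-geranylacetone
Product: 4 (5S,6S,9S)-5,6:9,10-diepoxy-6,10-dimethylundecan-2-one
Conditions: ent-Shi ketone (30 mol%), KHSO5 (as 2KHSO5·KHSO4·K2SO4), K2CO3, Bu4NHSO4, MeCN/CH2(OMe)2–aq. Na2B4O7 buffer (pH 10.5), 0 °C
Reagents that add atoms: potassium peroxymonosulfate KHSO5, [K+].[O-]S(=O)(=O)OO
Why: The same Shi epoxidation sets C3, C6 and C7 (squalene numbering) as S on both trisubstituted alkenes while the ketone is inert to the dioxirane.

Step 3
Reactants: 4 (5S,6S,9S)-5,6:9,10-diepoxy-6,10-dimethylundecan-2-one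
Product: 8 (6S,7S,10S)-6,7:10,11-diepoxy-7,11-dimethyldodec-1-en-3-one, via lithium enolate 5 (not isolated), via Mannich base 6 (not isolated), via trimethylammonium iodide 7 (not isolated)
Conditions: LiN(iPr)2, THF, −78 °C; [Me2N=CH2]I, −78 → 0 °C; MeI, Et2O, rt; NaHCO3, CH2Cl2/H2O, rt
Reagents that add atoms: Eschenmoser's salt (N,N-dimethylmethyleneiminium iodide), C=[N+](C)C.[I-]
Why: Kinetic deprotonation at the methyl group, Mannich reaction and Hofmann-type elimination of the quaternised amine (α-methylenation) add C12 and give the vinyl ketone; the epoxides survive the short low-temperature enolate stage.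

Step 4
Reactants: 2 diepoxyfarnesyl acetate; 8 diepoxy vinyl ketone
Product: 9 (3S,6S,7S,18S,19S,22S)-2,3:6,7:18,19:22,23-tetraepoxy-10-(triethylsilyloxy)-27-norsqualene-10Z,14E-diene
Conditions: NiCl2(dme) (10 mol%), neocuproine (10 mol%), Mn powder (3 equiv), Et3SiCl (1.5 equiv), DMF/THF, 0 °C → rt, slow addition of 8
Reagents that add atoms: chlorotriethylsilane, CC[Si](Cl)(CC)CC
Why: Proposed new method: a nickel-catalysed reductive conjugate allylation in which zerovalent nickel and Et3SiCl turn enone 8 into an η3-(1-silyloxyallyl)nickel chloride, Mn reduces it, the same metal centre ionises allylic acetate 2, and reductive elimination from the bis(allyl)nickel joins the two unhindered CH2 termini (C12–C13) and releases the enol silane regiodefined towards C11; the closest known reaction type is the nickel-catalysed reductive conjugate addition of aryl or alkyl halides to enones with chlorosilane trapping, here extended to an allylic ester (no stereocentre is formed, and both new olefin geometries are inconsequential later).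

Step 5
Reactants: 9 silyl enol ether tetraepoxide
Product: 11 tetracyclic keto diol (rings A–D closed; C10 ketone; 3S/22S carbinols; Δ15(16) isomer drawn as principal component of the kinetic olefin mixture), via bis-trimethylsilyl ether 10 (not isolated)
Conditions: Me3SiOTf (3 equiv), 2,6-di-tert-butyl-4-methylpyridine (4 equiv), CH2Cl2, −78 °C; then 1 M HCl, THF, 0 °C
Reagents that add atoms: none
Why: Lewis-acid-triggered epoxonium cascade (oxa- then carbacyclisation): each silylated terminal epoxide is opened at C2/C23 by the neighbouring epoxide oxygen and the bicyclic epoxonium ion is opened with inversion at C6/C19 by the enol silane (left) or the C14=C15 alkene (right), closing four trans-fused rings and setting the quaternary centres C6 and C19 from the Shi epoxides, with the C11 side chain equatorial.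

Step 6
Reactants: 11 tetracyclic keto diol (kinetic olefin mixture)
Product: 12 tetracyclic keto diol with the tetrasubstituted C14=C15 olefin
Conditions: p-TsOH·H2O (20 mol%), benzene, 70 °C
Reagents that add atoms: none
Why: Acid-catalysed olefin equilibration through the tertiary C15 cation funnels the Δ15(16), Δ15(28) and Δ14 isomers towards the thermodynamically favoured tetrasubstituted olefin and keeps C11 in its equatorial configuration; residual trisubstituted isomer is recycled.

Step 7
Reactants: 12 Δ14(15) keto diol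
Product: 13 14α,15α-epoxy keto diol
Conditions: dimethyldioxirane (1.1 equiv), acetone, −40 → 0 °C
Reagents that add atoms: dimethyldioxirane, CC1(C)OO1
Why: Electrophilic epoxidation of the most electron-rich alkene occurs from the α-face, anti to the allylic angular methyl C29, fixing the oxygen at C14 on the face required for the axial 14-OH.

Step 8
Reactants: 13 14α,15α-epoxy keto diol
Product: 14 10(27)-methylene 14α,15α-epoxy diol
Conditions: Ph3PCH3Br, KOtBu (excess), toluene/THF, 0 → 70 °C
Reagents that add atoms: methyltriphenylphosphonium bromide, C[P+](c1ccccc1)(c1ccccc1)c1ccccc1.[Br-]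
Why: Wittig methylenation of the hindered C10 ketone installs the exocyclic methylene regiospecifically; C11 is already the thermodynamic equatorial epimer and the epoxide and alkoxides are inert to the ylide.

Step 9
Reactants: 14 methylene epoxy diol
Product: 15 (3S,22S)-3,14α,22-triol with 15α-methyl
Conditions: LiEt3BH (excess), THF, 65 °C; then H2O
Reagents that add atoms: none
Why: Hydride opening of the epoxide follows the Fürst–Plattner rule: attack at C15 from the β-face gives the trans-diaxial product, so C15 is inverted (H axial, methyl equatorial, 15S) and C14 keeps its axial α-hydroxyl (14S).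

Step 10
Reactants: 15 triol
Product: 16 target CNP0218659.1, (6S,7S,11R,14S,15S,18S,19R)
Conditions: Dess–Martin periodinane (3 equiv), pyridine, CH2Cl2, rt
Reagents that add atoms: none
Why: Dess–Martin oxidation converts the two secondary carbinols at C3 and C22 into the oxepanone ketones and cannot touch the tertiary 14-OH or the exocyclic alkene.

**Compound list**
1 | (2E,6E)-farnesyl acetate | CC(=O)OC/C=C(\C)CC/C=C(\C)CCC=C(C)C | starting material
2 | (2E,6S,7S,10S)-6,7:10,11-diepoxy-3,7,11-trimethyldodec-2-en-1-yl acetate | CC(=O)OC/C=C(\C)CC[C@@H]1O[C@@]1(C)CC[C@@H]1OC1(C)C | intermediate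
3 | (E)-geranylacetone, (5E)-6,10-dimethylundeca-5,9-dien-2-one | CC(=O)CC/C=C(\C)CCC=C(C)C | starting material
4 | (5S,6S,9S)-5,6:9,10-diepoxy-6,10-dimethylundecan-2-one | CC(=O)CC[C@@H]1O[C@@]1(C)CC[C@@H]1OC1(C)C | intermediate
5 | kinetic lithium enolate of 4 (C1=C2 enolate) | [Li]OC(=C)CC[C@@H]1O[C@@]1(C)CC[C@@H]1OC1(C)C | intermediate
6 | (6S,7S,10S)-1-(dimethylamino)-6,7:10,11-diepoxy-7,11-dimethyldodecan-3-one (Mannich base) | CN(C)CCC(=O)CC[C@@H]1O[C@@]1(C)CC[C@@H]1OC1(C)C | intermediate
7 | N-methyl quaternary ammonium iodide of 6 | C[N+](C)(C)CCC(=O)CC[C@@H]1O[C@@]1(C)CC[C@@H]1OC1(C)C.[I-] | intermediate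
8 | (6S,7S,10S)-6,7:10,11-diepoxy-7,11-dimethyldodec-1-en-3-one | C=CC(=O)CC[C@@H]1O[C@@]1(C)CC[C@@H]1OC1(C)C | intermediate
9 | (3S,6S,7S,18S,19S,22S)-2,3:6,7:18,19:22,23-tetraepoxy-10-(triethylsilyloxy)-27-norsqualene-10Z,14E-diene (10E and 14Z isomers equally serviceable) | CC[Si](CC)(CC)O/C(CC[C@@H]1O[C@@]1(C)CC[C@@H]1OC1(C)C)=C\CC/C=C(\C)CC[C@@H]1O[C@@]1(C)CC[C@@H]1OC1(C)C | intermediate
10 | 3,22-bis(trimethylsilyl) ether of 11 | O=C1CC[C@@H]2OC(C)(C)[C@@H](O[Si](C)(C)C)CC[C@@]2(C)[C@@H]1CC[C@@H]1C(C)=CC[C@@H]2OC(C)(C)[C@@H](O[Si](C)(C)C)CC[C@]21C | intermediate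
11 | tetracyclic keto diol: rings A–D closed, C10 ketone (27-nor), (3S,22S)-diol, 14α-H, Δ15(16) olefin (principal isomer; Δ14 and Δ15(28) isomers accompany it); C6, C7, C11, C18, C19 as in the target | O=C1CC[C@@H]2OC(C)(C)[C@@H](O)CC[C@@]2(C)[C@@H]1CC[C@@H]1C(C)=CC[C@@H]2OC(C)(C)[C@@H](O)CC[C@]21C | intermediate
12 | the same keto diol with the tetrasubstituted C14=C15 olefin | O=C1CC[C@@H]2OC(C)(C)[C@@H](O)CC[C@@]2(C)[C@@H]1CCC1=C(C)CC[C@@H]2OC(C)(C)[C@@H](O)CC[C@]21C | intermediate
13 | 14α,15α-epoxide of 12 | O=C1CC[C@@H]2OC(C)(C)[C@@H](O)CC[C@@]2(C)[C@@H]1CC[C@@]12O[C@@]2(C)CC[C@@H]3OC(C)(C)[C@@H](O)CC[C@]31C | intermediate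
14 | 10(27)-methylene analogue of 13 (C10 ketone replaced by C=CH2) | C=C1CC[C@@H]2OC(C)(C)[C@@H](O)CC[C@@]2(C)[C@@H]1CC[C@@]12O[C@@]2(C)CC[C@@H]3OC(C)(C)[C@@H](O)CC[C@]31C | intermediate
15 | (3S,22S)-3,22-dihydroxy analogue of the target (14α-OH, 15α-methyl, 10(27)-ene) | C=C1CC[C@@H]2OC(C)(C)[C@@H](O)CC[C@@]2(C)[C@@H]1CC[C@]1(O)[C@@H](C)CC[C@@H]2OC(C)(C)[C@@H](O)CC[C@]21C | intermediate
16 | CNP0218659.1, (6S,7S,11R,14S,15S,18S,19R)-3,22-diketone with 10(27)-methylene and 14α-OH | C=C1CC[C@@H]2OC(C)(C)C(=O)CC[C@@]2(C)[C@@H]1CC[C@]1(O)[C@@H](C)CC[C@@H]2OC(C)(C)C(=O)CC[C@]21C | target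

**Step count and risks**

Total steps: 10. Longest linear sequence: 9 steps (3 → 16, steps 2–10).

Most likely to fail:

- **Step 4 (the proposed new coupling).** Homodimerisation of either allyl partner or opening of the epoxides by the chlorosilane could defeat it. The fallback uses known chemistry, sets out from 2 and comes back at 9. Pd(PPh3)4-catalysed exchange of the allylic acetate with PhSO2Na gives the allyl sulfone F1. Its α-lithio anion (n-BuLi, THF, −78 °C) adds 1,4 to vinyl ketone 8 and the enolate is trapped with Et3SiCl to give the C13-phenylsulfonyl enol silane F2. Reductive desulfonylation with catalytic PdCl2(dppp) and LiEt3BH at 0 °C then gives 9.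

- **Step 5 (two different cascades in one flask).** Each cascade type is precedented singly, but running both in one molecule may give a low yield. The fallback stages the cyclisations, sets out from 2 and comes back at 12. Diepoxide 2 alone is cyclised with Me3SiOTf and the pyridine base, then desilylated, to the bicyclic hydroxy allylic acetate F3 (kinetic olefin mixture). Acid equilibration as in step 6 gives the tetrasubstituted allylic acetate F4. F4 is joined to 8 by the step 4 coupling (or its sulfone variant), the free C22 hydroxyl being silylated by the excess Et3SiCl, to give the enol silane F5. A single enol-silane-terminated cascade on F5 (Me3SiOTf, base; then 1 M HCl) closes rings A and B and gives 12.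

- **Step 9 (hydride attack at a tertiary epoxide carbon with a syn-axial methyl).** The centre is very hindered and the epoxide may not open. The fallback replaces the opening by isomerisation and hydrogen-atom-transfer reduction, sets out from 13 and comes back at 15. Me3SiOTf/DBU in toluene isomerises the epoxide to the allylic silyl ether, and acidic work-up (which removes all silyl groups) gives the 14α-hydroxy-15(28)-methylene keto diol F6. Radical hydrogenation with Mn(dpm)3, PhSiH3 and t-BuOOH in i-PrOH reduces the exocyclic alkene to the thermodynamically favoured equatorial 15-methyl compound F7. Wittig methylenation of the C10 ketone (Ph3PCH3Br, KOtBu) then gives 15.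

**Further compounds**
F1 | step 4 | (2E,6S,7S,10S)-6,7:10,11-diepoxy-3,7,11-trimethyldodec-2-en-1-yl phenyl sulfone | O=S(=O)(C/C=C(\C)CC[C@@H]1O[C@@]1(C)CC[C@@H]1OC1(C)C)c1ccccc1
F2 | step 4 | 13-(phenylsulfonyl) derivative of 9 (C13 epimers) | CC[Si](CC)(CC)O/C(CC[C@@H]1O[C@@]1(C)CC[C@@H]1OC1(C)C)=C\CC(/C=C(\C)CC[C@@H]1O[C@@]1(C)CC[C@@H]1OC1(C)C)S(=O)(=O)c1ccccc1
F3 | step 5 | rings C/D hydroxy allylic acetate, (22S)-OH, 14α-H, Δ15(16) isomer drawn (kinetic olefin mixture) | CC(=O)OC[C@@H]1C(C)=CC[C@@H]2OC(C)(C)[C@@H](O)CC[C@]21C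
F4 | step 5 | rings C/D hydroxy allylic acetate with the tetrasubstituted C14=C15 olefin | CC(=O)OCC1=C(C)CC[C@@H]2OC(C)(C)[C@@H](O)CC[C@]21C
F5 | step 5 | 10-(triethylsilyloxy) enol ether carrying the left 2,3:6,7-diepoxide and the closed rings C/D (C14=C15 olefin, 22-O-triethylsilyl) | CC[Si](CC)(CC)O/C(CC[C@@H]1O[C@@]1(C)CC[C@@H]1OC1(C)C)=C\CCC1=C(C)CC[C@@H]2OC(C)(C)[C@@H](O[Si](CC)(CC)CC)CC[C@]21C
F6 | step 9 | tetracyclic keto triol: C10 ketone, (3S,22S)-diol, 14α-OH, 15(28)-methylene | O=C1CC[C@@H]2OC(C)(C)[C@@H](O)CC[C@@]2(C)[C@@H]1CC[C@]1(O)C(=C)CC[C@@H]2OC(C)(C)[C@@H](O)CC[C@]21C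
F7 | step 9 | tetracyclic keto triol: C10 ketone, (3S,22S)-diol, 14α-OH, 15α-methyl | O=C1CC[C@@H]2OC(C)(C)[C@@H](O)CC[C@@]2(C)[C@@H]1CC[C@]1(O)[C@@H](C)CC[C@@H]2OC(C)(C)[C@@H](O)CC[C@]21C
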